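**Plan**

Numbering (spiro[4.5]decane): ring A = C1 (CHOH), C2 (trienyl side chain), C3, C4, C5 (spiro); ring B = C5, C6 (hydroxypropyl), C7 (=C(Me)CHO), C8, C9, C10 (Me, OH).
Cuts, in retrosynthetic order: the C2–side-chain bond (epoxide opening by an alkenyllithium); C1–OH back to a C1 ketone; then in one event C4–C5 (1,2-shift), C6–C7 (alkyne–alkene cyclization) and the ylidene C–I (later C–Me). This leads to an acyclic 1,6-enyne that carries a 1-silyloxycyclobutyl group on the alkene.
Enabling feature: carbinol C1 sits next to the quaternary spiro C5, and C5 is flanked by C6–C7(sp2). A C1 ketone alpha to a quaternary centre that is beta to an exocyclic alkene is the retron of an alkyne-initiated cation cyclization terminated by semipinacol ring expansion of a cyclobutanol.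
Forward: linear enyne (C10 centre first), then ring B and ring A together in the key step (cyclobutane to cyclopentanone), methyl coupling, C1=C2 alkene, epoxide, union with the trienyl iodide, acetate, desilylation, enal.
Stereochemistry: C10 from Sharpless epoxidation; C5 and C6 relayed from C10 and the Z-alkene in the key step; ylidene geometry from anti carboauration/iodination; C1 and C2 from C10–OH-directed epoxidation and SN2 opening.

Key step: step 8

Remark: tert-butyl(3-iodopropoxy)diphenylsilane and hexa-1,5-diyne are taken as purchasable; the spiro[4.5]decane numbering above is used for all spiro intermediates.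

**Route**

Step 1
Reactants: 1 hexa-1,5-diyne
Product: 3 tert-butyl(hepta-2,6-diyn-1-yloxy)diphenylsilane, via lithium hepta-2,6-diyn-1-olate 2 (not isolated)
Conditions: 1 (3 equiv), n-BuLi (1 equiv), THF, −78 °C; (CH2O)n, −78 °C → rt; then t-BuPh2SiCl, rt
Reagents that add atoms: formaldehyde (from paraformaldehyde), C=O; tert-butyl(chloro)diphenylsilane, CC(C)(C)[Si](Cl)(c1ccccc1)c1ccccc1
Why: Monolithiation of the excess diyne, acetylide addition to formaldehyde and O-silylation of the lithium alkoxide in the same flask are standard acetylide and silyl ether chemistry.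

Step 2
Reactants: 3 tert-butyl(hepta-2,6-diyn-1-yloxy)diphenylsilane
Product: 5 (2E)-8-{[tert-butyl(diphenyl)silyl]oxy}-3-methyloct-2-en-6-yn-1-ol, via the E-alkenyl(dimethyl)alane 4 (not isolated)
Conditions: Me3Al (2 equiv), Cp2ZrCl2 (0.2 equiv), CH2Cl2, 0 °C → rt; then n-BuLi, THF, −78 °C; (CH2O)n, → rt
Reagents that add atoms: trimethylaluminium, C[Al](C)C; formaldehyde (from paraformaldehyde), C=O
Why: Zirconium-catalysed methylalumination (Negishi carboalumination) adds methyl and aluminium syn and regioselectively across the terminal alkyne only, and hydroxymethylation of the derived alanate with retention should fix the E-trisubstituted allylic alcohol.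

Step 3
Reactants: 5 (2E)-8-{[tert-butyl(diphenyl)silyl]oxy}-3-methyloct-2-en-6-yn-1-ol
Product: 6 [(2S,3S)-3-(5-{[tert-butyl(diphenyl)silyl]oxy}pent-3-yn-1-yl)-3-methyloxiran-2-yl]methanol
Conditions: Ti(OiPr)4 (10 mol %), L-(+)-diethyl tartrate (12 mol %), t-BuOOH, 4 Å molecular sieves, CH2Cl2, −20 °C
Reagents that add atoms: tert-butyl hydroperoxide, CC(C)(C)OO
Why: Sharpless asymmetric epoxidation with the L-(+)-tartrate delivers oxygen to the face of the E-allylic alcohol that gives the (2S,3S)-epoxide, which sets the future C10 carbinol centre by reagent control.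

Step 4
Reactants: 6 [(2S,3S)-3-(5-{[tert-butyl(diphenyl)silyl]oxy}pent-3-yn-1-yl)-3-methyloxiran-2-yl]methanol
Product: 7 tert-butyl({5-[(2S,3R)-3-(chloromethyl)-2-methyloxiran-2-yl]pent-2-yn-1-yl}oxy)diphenylsilane
Conditions: PPh3, CCl4, NaHCO3, reflux
Reagents that add atoms: carbon tetrachloride, ClC(Cl)(Cl)Cl
Why: The Appel reaction converts the primary alcohol into the chloride under neutral conditions without opening the epoxide.

Step 5
Reactants: 7 tert-butyl({5-[(2S,3R)-3-(chloromethyl)-2-methyloxiran-2-yl]pent-2-yn-1-yl}oxy)diphenylsilane; 8 tert-butyl(3-iodopropoxy)diphenylsilane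
Product: 10 (6S)-1,11-bis{[tert-butyl(diphenyl)silyl]oxy}-6-methylundeca-4,9-diyn-6-ol, via the dilithium alkoxide acetylide 9 (not isolated)
Conditions: LiN(i-Pr)2 (3.1 equiv), THF, −78 → −30 °C; then DMPU, 8, −30 °C → rt
Reagents that add atoms: none
Why: Base-induced eliminative opening of the 2,3-epoxy chloride gives the tertiary propargylic alkoxide with the carbinol C–O bond untouched, and the lithium acetylide formed by the third equivalent of base is C-alkylated by the primary iodide (acetylide alkylation).

Step 6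
Reactants: 10 (6S)-1,11-bis{[tert-butyl(diphenyl)silyl]oxy}-6-methylundeca-4,9-diyn-6-ol
Product: 12 (4Z,6S)-1,11-bis{[tert-butyl(diphenyl)silyl]oxy}-5-iodo-6-methylundec-4-en-9-yn-6-ol, via the Z-alkenylstannane 11 (not isolated)
Conditions: [Cp*RuCl]4 (2.5 mol %), Bu3SnH (1.05 equiv, slow addition), CH2Cl2, rt; then I2, 0 °C
Reagents that add atoms: iodine, [I][I]
Why: Hydroxyl-directed ruthenium-catalysed trans-hydrostannation places tin on the alkyne carbon next to the free tertiary carbinol and hydrogen anti to it, the alkyne flanked only by a silyl ether is expected to react more slowly, and iododestannylation with retention gives the Z-iodoalkene.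

Step 7
Reactants: 12 (4Z,6S)-1,11-bis{[tert-butyl(diphenyl)silyl]oxy}-5-iodo-6-methylundec-4-en-9-yn-6-ol; 13 cyclobutanone
Product: 16 (4Z,6S)-1,11-bis{[tert-butyl(diphenyl)silyl]oxy}-6-methyl-6-[(triethylsilyl)oxy]-5-{1-[(triethylsilyl)oxy]cyclobutyl}undec-4-en-9-yne, via the lithium alkoxide alkenyllithium 14 (not isolated), via the dilithium dialkoxide 15 (not isolated)
Conditions: MeLi (1.0 equiv), Et2O, −78 °C; t-BuLi (2.1 equiv), −78 °C; 13, −78 °C; then Et3SiOTf (2.5 equiv), −78 → 0 °C
Reagents that add atoms: triethylsilyl trifluoromethanesulfonate, CC[Si](CC)(CC)OS(=O)(=O)C(F)(F)F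
Why: Iodine–lithium exchange with retention of alkene geometry, 1,2-addition of the alkenyllithium to the strained, reactive cyclobutanone and silylation of both tertiary lithium alkoxides by the silyl triflate are standard organolithium operations run in one flask.

Step 8
Reactants: 16 (4Z,6S)-1,11-bis{[tert-butyl(diphenyl)silyl]oxy}-6-methyl-6-[(triethylsilyl)oxy]-5-{1-[(triethylsilyl)oxy]cyclobutyl}undec-4-en-9-yne
Product: 17 6-(3-{[tert-butyl(diphenyl)silyl]oxy}propyl)-7-[(E)-2-{[tert-butyl(diphenyl)silyl]oxy}-1-iodoethylidene]-10-methyl-10-[(triethylsilyl)oxy]spiro[4.5]decan-1-one (C5, C6, C10 arranged as in the target; iodine cis to C8)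
Conditions: Ph3PAuNTf2 (5 mol %), N-iodosuccinimide (1.2 equiv), 4 Å molecular sieves, CH2Cl2, −40 → −10 °C, dark
Reagents that add atoms: N-iodosuccinimide, O=C1CCC(=O)N1I
Why: Proposed new method: the cationic monovalent gold catalyst π-activates the alkyne, the CH terminus of the Z-alkene attacks the alkyne carbon remote from the silyloxymethyl group, the tertiary cation developing at the future C5 is quenched in the same event by anti 1,2-shift of a cyclobutane C–C bond (ring expansion of the four-membered ring to the cyclopentanone), and N-iodosuccinimide iododeaurates the alkenylgold with retention while the succinimide anion takes the triethylsilyl group from the oxocarbenium ion. The closest known reaction types are gold-catalysed enyne cyclizations terminated by a pinacol shift of a silyloxy carbinol, iododeauration of alkenylgold intermediates by N-iodosuccinimide and semipinacol ring expansion of 1-alkenylcyclobutanols, which have not been combined on a 1,6-enyne with a cyclobutyl terminator. Ring B closes 6-exo-dig at the alkyne (both alkene carbons become ring members), and ring A is not closed by cyclization but arises from the cyclobutane by the 1,2-shift. C5 and C6 are set relative to each other by anti addition across the alkene of defined Z geometry and relative to C10 by a chair-like transition state in which the C6 chain is equatorial, the C10 methyl is axial and the smaller C10 silyloxy group lies in the alkene plane next to the bulky silyloxycyclobutyl group (allylic 1,2-strain), while the exocyclic alkene geometry follows from anti carboauration, which places iodine trans to C6. The step needs attack at the internal alkyne carbon (six- and not seven-membered ring, helped by the propargylic oxygen, which disfavours positive charge at the other carbon), cyclobutane migration instead of methyl migration from C10 (release of ring strain) and iodination instead of protodeauration (no proton is released because both carbinols are silylated), and direct iodonium attack on the alkene should be slowed by its two allylic silyloxy groups.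

Step 9
Reactants: 17 the iodo spiro ketone
Product: 18 6-(3-{[tert-butyl(diphenyl)silyl]oxy}propyl)-7-[(Z)-1-{[tert-butyl(diphenyl)silyl]oxy}propan-2-ylidene]-10-methyl-10-[(triethylsilyl)oxy]spiro[4.5]decan-1-one (silyloxymethyl cis to C6, methyl cis to C8)
Conditions: Me2Zn (2 equiv), Pd(t-Bu3P)2 (5 mol %), THF, 0 °C → rt
Reagents that add atoms: dimethylzinc, C[Zn]C
Why: Negishi cross-coupling of the alkenyl iodide with dimethylzinc proceeds with retention of alkene geometry and tolerates the hindered ketone, which completes the tetrasubstituted alkene.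

Step 10
Reactants: 18 the methylated spiro ketone
Product: 19 the corresponding spiro[4.5]dec-1-en-1-yl trifluoromethanesulfonate
Conditions: KN(SiMe3)2, PhNTf2, THF, −78 °C
Reagents that add atoms: N-phenylbis(trifluoromethanesulfonimide), O=S(=O)(N(c1ccccc1)S(=O)(=O)C(F)(F)F)C(F)(F)F
Why: The ketone can enolize only toward C2 because C5 is quaternary, and O-triflation of the potassium enolate gives the enol triflate.

Step 11
Reactants: 19 the enol triflate
Product: 20 6-(3-{[tert-butyl(diphenyl)silyl]oxy}propyl)-7-[(Z)-1-{[tert-butyl(diphenyl)silyl]oxy}propan-2-ylidene]-10-methyl-10-[(triethylsilyl)oxy]spiro[4.5]dec-1-ene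
Conditions: Pd(OAc)2 (5 mol %), PPh3, HCO2H, n-Bu3N, DMF, 60 °C
Reagents that add atoms: none
Why: Palladium-catalysed formate reduction of the enol triflate (oxidative addition, formate exchange, decarboxylation, reductive elimination) replaces the triflate by hydrogen and gives the C1=C2 cyclopentene without touching the silyl ethers or the tetrasubstituted alkene.

Step 12
Reactants: 20 the spirodecene triethylsilyl ether
Product: 21 6-(3-{[tert-butyl(diphenyl)silyl]oxy}propyl)-7-[(Z)-1-{[tert-butyl(diphenyl)silyl]oxy}propan-2-ylidene]-10-methylspiro[4.5]dec-1-en-10-ol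
Conditions: HF·pyridine, pyridine, THF, 0 °C → rt
Reagents that add atoms: none
Why: Buffered HF·pyridine should cleave the triethylsilyl ether faster than the two primary tert-butyldiphenylsilyl ethers, and the hydroxyl is freed only now, after the C1 ketone is gone, so that no retro-aldol cleavage of a β-hydroxy ketone can occur.

Step 13
Reactants: 21 the spirodecenol
Product: 22 the 1,2-epoxide of 21 with the oxirane oxygen on the face of ring A that carries C10 (syn to the C10 hydroxyl)
Conditions: VO(acac)2 (5 mol %), t-BuOOH, CH2Cl2, 0 °C → rt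
Reagents that add atoms: tert-butyl hydroperoxide, CC(C)(C)OO
Why: Vanadium-catalysed hydroxyl-directed epoxidation delivers the peroxide oxygen from the bound tertiary C10 alkoxide to the homoallylic C1=C2 alkene on the face of ring A that carries C10, which sets the C1–O configuration, while the tetrasubstituted alkene lies out of reach of the bound oxidant.

Step 14
Reactants: 23 but-2-yne-1,4-diol
Product: 24 4-{[tert-butyl(dimethyl)silyl]oxy}but-2-yn-1-ol
Conditions: NaH (1.0 equiv), THF, 0 °C; then t-BuMe2SiCl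
Reagents that add atoms: tert-butyl(chloro)dimethylsilane, CC(C)(C)[Si](C)(C)Cl
Why: Monodeprotonation of the symmetrical diol and silylation of the monoalkoxide is the standard monosilylation of a symmetrical diol.

Step 15
Reactants: 24 4-{[tert-butyl(dimethyl)silyl]oxy}but-2-yn-1-ol
Product: 26 (2Z)-4-{[tert-butyl(dimethyl)silyl]oxy}-3-iodobut-2-en-1-ol, via the sodium alkenylalanate 25 (not isolated)
Conditions: NaAlH2(OCH2CH2OMe)2, THF, 0 °C; then I2, −78 °C
Reagents that add atoms: iodine, [I][I]
Why: Alkoxide-directed trans-hydroalumination of the propargylic alcohol places aluminium on the distal alkyne carbon in a five-membered alanate, and iodinolysis with retention gives the Z-iodoalkene with iodine cis to the hydroxymethyl group.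

Step 16
Reactants: 26 (2Z)-4-{[tert-butyl(dimethyl)silyl]oxy}-3-iodobut-2-en-1-ol
Product: 27 (2Z)-4-{[tert-butyl(dimethyl)silyl]oxy}-3-iodobut-2-enal
Conditions: MnO2, CH2Cl2, rt
Reagents that add atoms: none
Why: MnO2 oxidizes the allylic alcohol to the enal under neutral conditions that preserve the Z-iodoalkene.

Step 17
Reactants: 28 2-methylprop-2-en-1-ol; 29 1-bromo-3-methylbut-2-ene
Product: 31 6-methyl-2-methylidenehept-5-en-1-ol, via the dilithio dianion 30 (not isolated)
Conditions: n-BuLi (2.2 equiv), TMEDA, Et2O/hexane, 0 °C → rt; then 29, THF, −78 °C → rt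
Reagents that add atoms: none
Why: Alkoxide-directed allylic lithiation gives the dianion of the allylic alcohol, which is alkylated at carbon by the allylic bromide in an SN2 reaction.

Step 18
Reactants: 31 6-methyl-2-methylidenehept-5-en-1-ol
Product: 32 2-(bromomethyl)-6-methylhepta-1,5-diene
Conditions: PBr3, Et2O, −10 °C
Reagents that add atoms: phosphorus tribromide, BrP(Br)Br
Why: PBr3 converts the primary allylic alcohol into the bromide, and any allylic transposition is degenerate in this 2-substituted allyl system.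

Step 19
Reactants: 32 2-(bromomethyl)-6-methylhepta-1,5-diene
Product: 33 diethyl (6-methyl-2-methylidenehept-5-en-1-yl)phosphonate
Conditions: P(OEt)3 (neat), 120 °C
Reagents that add atoms: triethyl phosphite, CCOP(OCC)OCC
Why: The Michaelis–Arbuzov reaction of the allylic bromide with triethyl phosphite gives the allylic phosphonate.

Step 20
Reactants: 33 diethyl (6-methyl-2-methylidenehept-5-en-1-yl)phosphonate; 27 (2Z)-4-{[tert-butyl(dimethyl)silyl]oxy}-3-iodobut-2-enal
Product: 35 tert-butyl{[(2Z,4E)-2-iodo-10-methyl-6-methylideneundeca-2,4,9-trien-1-yl]oxy}dimethylsilane, via the lithiated phosphonate 34 (not isolated)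
Conditions: n-BuLi, THF, −78 °C; then 27, −78 °C → rt
Reagents that add atoms: none
Why: Horner–Wadsworth–Emmons olefination of the enal with the lithiated allylic phosphonate should form the new disubstituted alkene with E geometry and leave the Z-iodoalkene untouched.

Step 21
Reactants: 35 tert-butyl{[(2Z,4E)-2-iodo-10-methyl-6-methylideneundeca-2,4,9-trien-1-yl]oxy}dimethylsilane; 22 the epoxide
Product: 38 the (1S,2S,5S,6R,10S)-configured target skeleton with the side-chain CH2O as tert-butyldimethylsilyl ether, the C6 propyl oxygen and the ylidene CH2O as tert-butyldiphenylsilyl ethers and free C1 and C10 hydroxyls, via the trienyllithium 36 (not isolated), via the lithium C10 alkoxide 37 (not isolated)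
Conditions: 35, t-BuLi (2.0 equiv), Et2O, −78 °C; 22, MeLi (1.0 equiv), THF, −78 °C; mix, BF3·OEt2 (2 equiv), −78 → −40 °C
Reagents that add atoms: none
Why: Iodine–lithium exchange with retention gives the alkenyllithium, which under BF3·OEt2 activation opens the epoxide by SN2 attack at C2, the carbon remote from the quaternary spiro centre, anti to the epoxide oxygen, so that the side chain at C2 ends up trans to the C1 hydroxyl.

Step 22
Reactants: 38 the coupled tris-silyl ether
Product: 39 the primary allylic alcohol of the side chain (both tert-butyldiphenylsilyl ethers retained)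
Conditions: PPTS, MeOH, 0 °C → rt
Reagents that add atoms: none
Why: Mild acidic methanolysis removes the primary tert-butyldimethylsilyl ether selectively in the presence of the more robust tert-butyldiphenylsilyl ethers.

Step 23
Reactants: 39 the side-chain allylic alcohol
Product: 40 the side-chain acetate
Conditions: Ac2O (1.1 equiv), pyridine, CH2Cl2, −20 → 0 °C
Reagents that add atoms: acetic anhydride, CC(=O)OC(C)=O
Why: The unhindered primary allylic alcohol is acetylated much faster than the neopentyl-type secondary C1 hydroxyl and the tertiary C10 hydroxyl.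

Step 24
Reactants: 40 the acetate bis-silyl ether
Product: 41 the target with CH2OH in place of CHO on the C7 ylidene carbon
Conditions: HF·pyridine, pyridine, THF, rt
Reagents that add atoms: none
Why: HF·pyridine cleaves both primary tert-butyldiphenylsilyl ethers without affecting the acetate or the polyene.

Step 25
Reactants: 41 the allylic alcohol acetate
Product: 42 CNP0204268.2 (target)
Conditions: MnO2, CH2Cl2, rt
Reagents that add atoms: none
Why: MnO2 oxidizes only the allylic primary alcohol on the tetrasubstituted alkene to the Z-enal, whereas the saturated primary, the homoallylic secondary and the tertiary hydroxyl groups are not oxidized.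

**Compound list**

1 | hexa-1,5-diyne | C#CCCC#C | starting material
2 | lithium hepta-2,6-diyn-1-olate (not isolated) | [Li]OCC#CCCC#C | intermediate
3 | tert-butyl(hepta-2,6-diyn-1-yloxy)diphenylsilane | C#CCCC#CCO[Si](c1ccccc1)(c1ccccc1)C(C)(C)C | intermediate
4 | [(1E)-7-{[tert-butyl(diphenyl)silyl]oxy}-2-methylhept-1-en-5-yn-1-yl]dimethylalumane (not isolated) | C[Al](C)/C=C(\C)CCC#CCO[Si](c1ccccc1)(c1ccccc1)C(C)(C)C | intermediate
5 | (2E)-8-{[tert-butyl(diphenyl)silyl]oxy}-3-methyloct-2-en-6-yn-1-ol | OC/C=C(\C)CCC#CCO[Si](c1ccccc1)(c1ccccc1)C(C)(C)C | intermediate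
6 | [(2S,3S)-3-(5-{[tert-butyl(diphenyl)silyl]oxy}pent-3-yn-1-yl)-3-methyloxiran-2-yl]methanol | CC(C)(C)[Si](c1ccccc1)(c1ccccc1)OCC#CCC[C@]1(C)O[C@H]1CO | intermediate
7 | tert-butyl({5-[(2S,3R)-3-(chloromethyl)-2-methyloxiran-2-yl]pent-2-yn-1-yl}oxy)diphenylsilane | CC(C)(C)[Si](c1ccccc1)(c1ccccc1)OCC#CCC[C@]1(C)O[C@H]1CCl | intermediate
8 | tert-butyl(3-iodopropoxy)diphenylsilane | ICCCO[Si](c1ccccc1)(c1ccccc1)C(C)(C)C | starting material
9 | dilithium (3S)-8-{[tert-butyl(diphenyl)silyl]oxy}-3-methylocta-1,6-diyn-1-id-3-olate (not isolated) | CC(C)(C)[Si](c1ccccc1)(c1ccccc1)OCC#CCC[C@](C#C[Li])(C)O[Li] | intermediate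
10 | (6S)-1,11-bis{[tert-butyl(diphenyl)silyl]oxy}-6-methylundeca-4,9-diyn-6-ol | CC(C)(C)[Si](c1ccccc1)(c1ccccc1)OCC#CCC[C@](C#CCCCO[Si](c1ccccc1)(c1ccccc1)C(C)(C)C)(C)O | intermediate
11 | (4Z,6S)-1,11-bis{[tert-butyl(diphenyl)silyl]oxy}-6-methyl-5-(tributylstannyl)undec-4-en-9-yn-6-ol (not isolated) | CC(C)(C)[Si](c1ccccc1)(c1ccccc1)OCC#CCC[C@](/C(=C/CCCO[Si](c1ccccc1)(c1ccccc1)C(C)(C)C)[Sn](CCCC)(CCCC)CCCC)(C)O | intermediate
12 | (4Z,6S)-1,11-bis{[tert-butyl(diphenyl)silyl]oxy}-5-iodo-6-methylundec-4-en-9-yn-6-ol | CC(C)(C)[Si](c1ccccc1)(c1ccccc1)OCC#CCC[C@](/C(I)=C/CCCO[Si](c1ccccc1)(c1ccccc1)C(C)(C)C)(C)O | intermediate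
13 | cyclobutanone | O=C1CCC1 | starting material
14 | lithium alkoxide alkenyllithium from 12 (lithium on C5 and on the C6 oxygen; not isolated) | CC(C)(C)[Si](c1ccccc1)(c1ccccc1)OCC#CCC[C@](/C([Li])=C/CCCO[Si](c1ccccc1)(c1ccccc1)C(C)(C)C)(C)O[Li] | intermediate
15 | dilithium dialkoxide, adduct of 14 and cyclobutanone (not isolated) | CC(C)(C)[Si](c1ccccc1)(c1ccccc1)OCC#CCC[C@](/C(=C/CCCO[Si](c1ccccc1)(c1ccccc1)C(C)(C)C)C1(O[Li])CCC1)(C)O[Li] | intermediate
16 | (4Z,6S)-1,11-bis{[tert-butyl(diphenyl)silyl]oxy}-6-methyl-6-[(triethylsilyl)oxy]-5-{1-[(triethylsilyl)oxy]cyclobutyl}undec-4-en-9-yne (propyl chain cis to the cyclobutyl group) | CC(C)(C)[Si](c1ccccc1)(c1ccccc1)OCC#CCC[C@](/C(=C/CCCO[Si](c1ccccc1)(c1ccccc1)C(C)(C)C)C1(O[Si](CC)(CC)CC)CCC1)(C)O[Si](CC)(CC)CC | intermediate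
17 | 6-(3-{[tert-butyl(diphenyl)silyl]oxy}propyl)-7-[(E)-2-{[tert-butyl(diphenyl)silyl]oxy}-1-iodoethylidene]-10-methyl-10-[(triethylsilyl)oxy]spiro[4.5]decan-1-one (C5, C6, C10 arranged as in the target; iodine cis to C8) | O=C1CCC[C@]12[C@H](CCCO[Si](c3ccccc3)(c3ccccc3)C(C)(C)C)/C(=C(/I)CO[Si](c3ccccc3)(c3ccccc3)C(C)(C)C)CC[C@]2(C)O[Si](CC)(CC)CC | intermediate
18 | 6-(3-{[tert-butyl(diphenyl)silyl]oxy}propyl)-7-[(Z)-1-{[tert-butyl(diphenyl)silyl]oxy}propan-2-ylidene]-10-methyl-10-[(triethylsilyl)oxy]spiro[4.5]decan-1-one (C5, C6, C10 arranged as in the target) | O=C1CCC[C@]12[C@H](CCCO[Si](c3ccccc3)(c3ccccc3)C(C)(C)C)/C(=C(/C)CO[Si](c3ccccc3)(c3ccccc3)C(C)(C)C)CC[C@]2(C)O[Si](CC)(CC)CC | intermediate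
19 | spiro[4.5]dec-1-en-1-yl trifluoromethanesulfonate derived from 18 | O=S(=O)(OC1=CCC[C@]12[C@H](CCCO[Si](c3ccccc3)(c3ccccc3)C(C)(C)C)/C(=C(/C)CO[Si](c3ccccc3)(c3ccccc3)C(C)(C)C)CC[C@]2(C)O[Si](CC)(CC)CC)C(F)(F)F | intermediate
20 | 6-(3-{[tert-butyl(diphenyl)silyl]oxy}propyl)-7-[(Z)-1-{[tert-butyl(diphenyl)silyl]oxy}propan-2-ylidene]-10-methyl-10-[(triethylsilyl)oxy]spiro[4.5]dec-1-ene | C1=CCC[C@]12[C@H](CCCO[Si](c3ccccc3)(c3ccccc3)C(C)(C)C)/C(=C(/C)CO[Si](c3ccccc3)(c3ccccc3)C(C)(C)C)CC[C@]2(C)O[Si](CC)(CC)CC | intermediate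
21 | 6-(3-{[tert-butyl(diphenyl)silyl]oxy}propyl)-7-[(Z)-1-{[tert-butyl(diphenyl)silyl]oxy}propan-2-ylidene]-10-methylspiro[4.5]dec-1-en-10-ol | C1=CCC[C@]12[C@H](CCCO[Si](c3ccccc3)(c3ccccc3)C(C)(C)C)/C(=C(/C)CO[Si](c3ccccc3)(c3ccccc3)C(C)(C)C)CC[C@]2(C)O | intermediate
22 | 1,2-epoxide of 21, oxirane oxygen syn to the C10 hydroxyl | [C@H]12CC[C@]3([C@H](CCCO[Si](c4ccccc4)(c4ccccc4)C(C)(C)C)/C(=C(/C)CO[Si](c4ccccc4)(c4ccccc4)C(C)(C)C)CC[C@]3(C)O)[C@H]1O2 | intermediate
23 | but-2-yne-1,4-diol | OCC#CCO | starting material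
24 | 4-{[tert-butyl(dimethyl)silyl]oxy}but-2-yn-1-ol | OCC#CCO[Si](C)(C)C(C)(C)C | intermediate
25 | sodium cyclic alkenylalanate (2,5-dihydro-1,2-oxaalumol-2-uide with two 2-methoxyethoxy groups on aluminium; not isolated) | [Na+].COCCO[Al-]1(OCCOC)OCC=C1CO[Si](C)(C)C(C)(C)C | intermediate
26 | (2Z)-4-{[tert-butyl(dimethyl)silyl]oxy}-3-iodobut-2-en-1-ol | OC/C=C(\I)CO[Si](C)(C)C(C)(C)C | intermediate
27 | (2Z)-4-{[tert-butyl(dimethyl)silyl]oxy}-3-iodobut-2-enal | O=C/C=C(\I)CO[Si](C)(C)C(C)(C)C | intermediate
28 | 2-methylprop-2-en-1-ol | C=C(C)CO | starting material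
29 | 1-bromo-3-methylbut-2-ene | CC(C)=CCBr | starting material
30 | dilithio dianion of 2-methylprop-2-en-1-ol (not isolated) | [Li]CC(=C)CO[Li] | intermediate
31 | 6-methyl-2-methylidenehept-5-en-1-ol | OCC(=C)CCC=C(C)C | intermediate
32 | 2-(bromomethyl)-6-methylhepta-1,5-diene | BrCC(=C)CCC=C(C)C | intermediate
33 | diethyl (6-methyl-2-methylidenehept-5-en-1-yl)phosphonate | CCOP(=O)(CC(=C)CCC=C(C)C)OCC | intermediate
34 | lithiated phosphonate (lithium on the carbon next to phosphorus; not isolated) | CCOP(=O)(C([Li])C(=C)CCC=C(C)C)OCC | intermediate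
35 | tert-butyl{[(2Z,4E)-2-iodo-10-methyl-6-methylideneundeca-2,4,9-trien-1-yl]oxy}dimethylsilane | C=C(/C=C/C=C(/CO[Si](C)(C)C(C)(C)C)I)CCC=C(C)C | intermediate
36 | trienyllithium from 35 (lithium in place of iodine; not isolated) | C=C(/C=C/C=C(/CO[Si](C)(C)C(C)(C)C)[Li])CCC=C(C)C | intermediate
37 | lithium C10 alkoxide of epoxide 22 (not isolated) | [C@H]12CC[C@]3([C@H](CCCO[Si](c4ccccc4)(c4ccccc4)C(C)(C)C)/C(=C(/C)CO[Si](c4ccccc4)(c4ccccc4)C(C)(C)C)CC[C@]3(C)O[Li])[C@H]1O2 | intermediate
38 | (1S,2S,5S,6R,10S) coupled product: target skeleton with side-chain CH2O–SiMe2t-Bu, C6 propyl O–SiPh2t-Bu, ylidene CH2O–SiPh2t-Bu, free C1 and C10 hydroxyls | C=C(/C=C/C=C(/CO[Si](C)(C)C(C)(C)C)[C@@H]1CC[C@]2([C@H](CCCO[Si](c3ccccc3)(c3ccccc3)C(C)(C)C)/C(=C(/C)CO[Si](c3ccccc3)(c3ccccc3)C(C)(C)C)CC[C@]2(C)O)[C@H]1O)CCC=C(C)C | intermediate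
39 | as 38 with the side-chain primary allylic alcohol free | C=C(/C=C/C=C(/CO)[C@@H]1CC[C@]2([C@H](CCCO[Si](c3ccccc3)(c3ccccc3)C(C)(C)C)/C(=C(/C)CO[Si](c3ccccc3)(c3ccccc3)C(C)(C)C)CC[C@]2(C)O)[C@H]1O)CCC=C(C)C | intermediate
40 | as 39 with the side-chain alcohol acetylated | C=C(/C=C/C=C(/COC(C)=O)[C@@H]1CC[C@]2([C@H](CCCO[Si](c3ccccc3)(c3ccccc3)C(C)(C)C)/C(=C(/C)CO[Si](c3ccccc3)(c3ccccc3)C(C)(C)C)CC[C@]2(C)O)[C@H]1O)CCC=C(C)C | intermediate
41 | target with CH2OH in place of CHO on the C7 ylidene carbon | C=C(/C=C/C=C(/COC(C)=O)[C@@H]1CC[C@]2([C@H](CCCO)/C(=C(/C)CO)CC[C@]2(C)O)[C@H]1O)CCC=C(C)C | intermediate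
42 | CNP0204268.2: (1S,2S,5S,6R,10S,7Z)-2-[(2E,4E)-1-acetoxy-10-methyl-6-methylideneundeca-2,4,9-trien-2-yl]-1,10-dihydroxy-6-(3-hydroxypropyl)-10-methyl-7-(1-oxopropan-2-ylidene)spiro[4.5]decane | C=C(/C=C/C=C(/COC(C)=O)[C@@H]1CC[C@]2([C@H](CCCO)/C(=C(/C)C=O)CC[C@]2(C)O)[C@H]1O)CCC=C(C)C | target

**Count and risks**

Total step count: 25. Longest linear sequence: 18 steps (steps 1–13, then 21–25).

Steps most likely to fail:

Step 8. What may go wrong: iodonium transfer to the trisubstituted alkene before the gold-bound alkyne is attacked, oxygen attack of the C10 silyl ether on the activated alkyne, methyl migration from C10 in place of cyclobutane migration, or poor relay of configuration from C10 through a boat-like closure. The fallback uses two separate known events. It sets out from 16: N-iodosuccinimide alone in CH2Cl2 effects the iodonium-induced semipinacol ring expansion of the 1-alkenylcyclobutyl silyl ether and gives the secondary iodide 2-(4-{[tert-butyl(diphenyl)silyl]oxy}-1-iodobutyl)-2-(7-{[tert-butyl(diphenyl)silyl]oxy}-2-[(triethylsilyl)oxy]hept-5-yn-2-yl)cyclopentan-1-one F1. An iodine atom-transfer radical cyclization ((Bu3Sn)2 cat., hν, benzene, 80 °C) then closes ring B 6-exo-dig onto the alkyne and should transfer iodine to the exocyclic alkenyl radical from the less hindered C8 side. This comes back to the route at 17; diastereomers at C5 and C6 would be separated at that point.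

Step 21. What may go wrong: Lewis acid-induced rearrangement of the epoxide (hydride shift to a C1 ketone) faster than C–C bond formation, slow addition of the branched trienyllithium at C2, or silyl migration from oxygen to carbon in the 2-(silyloxymethyl)alkenyllithium. The fallback sets out from 22 (as its alkoxide 37) and the smaller iodide 26: the dilithio derivative of 26 (MeLi, then t-BuLi, −78 °C) opens the epoxide under BF3·OEt2 and gives the analogue of 38 that carries a (2E)-1-{[tert-butyl(dimethyl)silyl]oxy}-4-hydroxybut-2-en-2-yl group at C2 (hydroxymethyl cis to ring carbon C2) F2. MnO2 oxidizes only its allylic primary alcohol to the corresponding 4-oxobut-2-en-2-yl enal F3. Horner–Wadsworth–Emmons olefination with an excess of the lithiated phosphonate 34 then forms the E-diene and comes back to the route at 38.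

Step 13. What may go wrong: weak direction by the hindered tertiary homoallylic alcohol, so that oxidation of the electron-rich tetrasubstituted alkene or attack on the wrong face of ring A competes. The fallback sets out from 21: the lithium alkoxide is carboxylated (n-BuLi, CO2, THF) and treated with iodine. Iodocarbonate cyclization delivers the carbonate oxygen to C1 on the C10 face and iodine to C2 on the opposite face, while an iodonium ion on the other alkene has no internal nucleophile and reverts; this gives the six-membered cyclic carbonate bridging O1 and O10 with iodine at C2 trans to O1 F4. K2CO3 in methanol cleaves the carbonate and the C1 alkoxide displaces the iodide with inversion, which comes back to the route at 22.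

Further compounds
F1 | step 8 | 2-(4-{[tert-butyl(diphenyl)silyl]oxy}-1-iodobutyl)-2-(7-{[tert-butyl(diphenyl)silyl]oxy}-2-[(triethylsilyl)oxy]hept-5-yn-2-yl)cyclopentan-1-one | O=C1CCC[C@@]1([C@H](CCCO[Si](c2ccccc2)(c2ccccc2)C(C)(C)C)I)[C@@](C)(O[Si](CC)(CC)CC)CCC#CCO[Si](c2ccccc2)(c2ccccc2)C(C)(C)C
F2 | step 21 | analogue of 38 with a (2E)-1-{[tert-butyl(dimethyl)silyl]oxy}-4-hydroxybut-2-en-2-yl group at C2 | OC/C=C(/CO[Si](C)(C)C(C)(C)C)[C@@H]1CC[C@]2([C@H](CCCO[Si](c3ccccc3)(c3ccccc3)C(C)(C)C)/C(=C(/C)CO[Si](c3ccccc3)(c3ccccc3)C(C)(C)C)CC[C@]2(C)O)[C@H]1O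
F3 | step 21 | analogue of 38 with a (2E)-1-{[tert-butyl(dimethyl)silyl]oxy}-4-oxobut-2-en-2-yl group at C2 | O=C/C=C(/CO[Si](C)(C)C(C)(C)C)[C@@H]1CC[C@]2([C@H](CCCO[Si](c3ccccc3)(c3ccccc3)C(C)(C)C)/C(=C(/C)CO[Si](c3ccccc3)(c3ccccc3)C(C)(C)C)CC[C@]2(C)O)[C@H]1O
F4 | step 13 | cyclic carbonate of the 1,10-diol derived from 21 with iodine at C2 trans to O1 | I[C@@H]1CC[C@]23[C@H](CCCO[Si](c4ccccc4)(c4ccccc4)C(C)(C)C)/C(=C(/C)CO[Si](c4ccccc4)(c4ccccc4)C(C)(C)C)CC[C@]3(C)OC(=O)O[C@@H]12
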